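Remark on the chemistry: natural (−)-α-santonin (11S) is assumed; decalin compounds are numbered as eudesmanes with α/β descriptors (β = face of the C10 methyl) and ring-opened compounds as germacranes. The configurations required of the fragmentation substrate (1β-sulfonate, 2α,3α-oxirane, 5α-hydroxyl, 8α-oxygen) and of its E-configured product were re-derived from the target and are consistent, so only spectator groups and the order of operations are altered.

## Structural features

The target is a germacranolide: a ten-membered carbocycle (C1–C10) with an α-methylene-γ-butyrolactone fused trans across C6–C7, a methacrylate on O8, a free secondary hydroxyl on C5 and an exocyclic methylene (C15) on C4. Two oxiranes lie side by side on one arc of the ring, a trans-trisubstituted one at C1–C10 (C10 also carries the C14 methyl) and a cis-disubstituted one at C2–C3, so that C10, C1, C2 and C3 are four contiguous oxygenated stereocentres. On the other arc C5, C6, C7 and C8 form a second contiguous set, which gives eight stereocentres (1R,2S,3S,5R,6S,7R,8S,10R) on a conformationally mobile ring. The fragile groups are the two acrylate-type acceptors (α-methylene lactone and methacrylate), the two allylic-type oxiranes, which are prone to acid-induced transannular reactions, and the allylic C5 carbinol. The three oxygens O5, O6 and O8 are close enough for acyl migration or translactonisation. The real difficulty is the ten-membered ring with its stereodefined trisubstituted C1–C10 unit, which direct cyclisation forms poorly, together with oxygen at the unactivated C8 position. The key step exploits the transannular pair C5/C10 and the 1,3-relationship (through C10) of the oxygens on C1 and C5. With one extra bond C5–C10 the ring becomes the trans-decalin of a eudesmanolide whose C6, C7, lactone and C10 methyl coincide with α-santonin, and the array O–C1–C10–C5–O is a 1,3-diol monosulfonate set up for fragmentation. The C1–C10 oxirane and the C5 carbinol can then be drawn from the olefin and the ketone that this fragmentation leaves behind.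

## Logic of the disconnections

24 ⇒ 23. The C5–H bond is cut, tracing the carbinol to the ketone. The ketone is what ring opening delivers, and holding C5 at the ketone level until the end makes 24 the only compound with a free secondary hydroxyl beside the ester, so O5 needs no protecting group. The forward step must add hydride 1,2 to an exocyclic enone in the presence of two acrylate acceptors and on the face that gives 5R.

23 ⇒ 22. Both C–O bonds of the C1–C10 oxirane are cut. Two stereocentres disappear and the E-trisubstituted olefin remains, the only olefin of 22 not conjugated to a carbonyl. The forward epoxidation must be neutral, selective for this olefin and peripheral on the conformer that keeps the C14 methyl on the β face.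

22 ⇒ 21 ⇒ 20. The transannular bond C5–C10 is re-formed, the C1=C10 π bond becomes the C1–O bond of a sulfonate and the C5 ketone becomes an alkoxide. The medium ring turns into a trans-decalin, and the olefin geometry is translated into the configuration at C1 (β, equatorial). In 20 the C8 oxygen already carries the methacrylate, so only two operations follow the ring opening. The demands are a C1–O bond anti-periplanar to C5–C10, a non-nucleophilic base, and survival of the ester and the α-methylene lactone during the short life of 21.

20 ⇒ 18 + 19, 18 ⇒ 17, 17 ⇒ 15 + 16. The acyl C–O bond at O8, the O–Si bond at O8 and the S–O bond at O1 are cut in turn. Sulfonylating first means that the acylation meets a single secondary hydroxyl, since O5 is tertiary. The forward steps require selective sulfonylation of the secondary 1β-hydroxyl of a 1,3-diol and a buffered fluoride source, so that the 5-hydroxy-1-sulfonate does not fragment early.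

15 ⇒ 14 ⇒ 13. The C1–H bond is cut and re-formed on the other face, an inversion through the ketone. On the decalin every reagent reaches C1 from the α face, away from the C10 methyl, so the equatorial 1β-carbinol can only arise by α delivery of hydride. The 5α-hydroxyl is used to deliver it, which also avoids free borohydride near the acrylate.

13 ⇒ 12 ⇒ 11 ⇒ 10. The C11=C13 bond is traced through a selenoxide to the 11-methyl lactone of the chiral pool. The unsaturation is placed after the last nucleophilic oxidant, hydrazine and aluminium alkoxide, and before the first ketone appears. The forward step must enolise the lactone in a bis-alkoxide and place selenium trans to H7.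

10 ⇒ 9 ⇒ 8 ⇒ 7. The O5–H/C4=C15 pair is traced to the 4,5-oxirane, and the four C–O bonds of both oxiranes are then cut back to one molecule of dioxygen and the ring A 2,4-diene. Three oxygenated centres (C2, C3, C5) and the C4 methylene thus come from one face-selective cycloaddition. The forward steps need α-face [4+2] addition, a syn bis-epoxide rearrangement and proton removal at C15 only.

7 ⇒ 6 ⇒ 5 ⇒ 4. The C1–O bond and the C2=C3 bond are traced to the 1,2-oxirane of a 3-ketone (1,3-oxygen transposition), and that oxirane to the C1=C2 bond of the cross-conjugated dienone. This reaches the oxidation pattern of the starting terpenoid. The forward steps need nucleophilic epoxidation of the less substituted enone and hydrazone chemistry that spares the lactone.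

4 ⇒ 2 + 3, 2 ⇒ 1. The O–Si bond and then the C8–O bond are cut, arriving at 1, which supplies all fifteen ring and lactone carbons, C6, C7, the lactone and the C10 methyl in the correct absolute sense. The demand is site- and stereoselective hydroxylation of an unactivated methylene, the weakest link of the plan.

## Other disconnections considered

Alternative 1: The cut is the C6–O bond of the lactone, and the precursor is the ten-membered seco acid with an E-C4=C5 olefin. In the forward step Pd(OAc)2 (divalent palladium) with a sulfoxide ligand and a quinone oxidant would cleave the allylic C6–H bond with help of the C12 carboxylate, and the tethered carboxylate would close the five-membered ring on the allyl terminus to give A1. In its favour, the order of events is biomimetic, O6 never needs protection, and the lactone, the most base-sensitive unit, appears last; on these two points it is better than the chosen plan. Against it, this reaction type is established for terminal olefins, whereas here the olefin is internal and trisubstituted with three different allylic positions (C3, C6, C15), one of them an oxirane carbon. Any zerovalent palladium in the cycle could ionise that vinyl oxirane, and both oxiranes would face a Lewis-acidic metal. A1 is also not the target: C4=C5 must still become the 5-hydroxy-4(15)-ene by an ene-type oxidation on a ring that holds every fragile group. In comparison, this disconnection leaves open how the ten-membered ring is made, which the chosen plan solves in the step that also fixes the olefin geometry. The fragmentation is stereospecific, while here site and face of C–O formation would rest on catalyst control. In step count it cannot be shorter, since the macrocycle with both oxiranes and the C8 ester must be assembled first.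

Alternative 2: The cut is C8–C9; in the reverse sense C1 and C6 are joined to give a six-membered ring. In the forward step the potassium alkoxide of a monoterpene-derived 1,2-dialkenyl cyclohexenol would undergo a [3,3] shift through a chair to an enolate and, after protonation, A2. In its favour, four atoms are added to the ring with a strong driving force, the E olefin comes from the chair, the C8 centre is set by chirality transfer as a C–Si bond (later C–O with retention by Fleming–Tamao oxidation), and the C5 oxygen is in place. No unactivated C–H oxidation at C8 is needed, which is better than the chosen plan. Mechanistically the two key steps are equals: both are concerted and stereospecific. Against it, A2 lacks the three lactone carbons. They would have to be attached at C7 beside a ketone that has a second, alkoxy-bearing α position, C6 would have to be reduced with control, and C6/C7 would be set on a flexible ring instead of coming from the chiral pool. The C1=C10–C2=C3–C4=C15 triene would need two site- and face-selective epoxidations, and the silane oxidation uses electrophilic conditions that the triene may not survive. In step economy at least eight operations would follow A2, against two after 22; the length before the key step is comparable.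

Alternative 3: The cut is the C2=C3 bond, with C15 traced to the terminal carbon of a vinyl group. In the forward step a ruthenium alkylidene (second-generation Grubbs catalyst) under ethylene would join the alkene terminus at C2 to the alkyne on C5 in the endo mode and give A3. In its favour, ring, cis olefin and exocyclic methylene would form in one event, no strong base meets the lactone, and A3 is one epoxidation from the target. That is one operation after the key step against two in the chosen plan, so on this count it is better. Against it, ten-membered ring closure by metathesis works against entropy and strain, and the endo/exo mode is not secured. The methacrylate and the α-methylene lactone can enter the catalytic cycle, and an allylic oxirane and a propargylic oxygen flank the reacting termini. The last epoxidation would have to pick C2=C3 of a diene while the free C5 hydroxyl steers reagents to C4=C15. The acyclic enyne must also carry six stereocentres built from scratch. In comparison, the chosen plan opens a ring with release of strain instead of closing one against it, and installs the 2,3-oxirane on a rigid decalin before the medium ring exists. The shorter end-game here is paid for by a longer precursor synthesis, so no overall saving is expected.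

Key step: step 13

## Route

Step 1
Reactants: 1 α-santonin
Product: 2 artemisin (8α-hydroxy-α-santonin)
Conditions: growing culture of an 8α-hydroxylating zygomycete (Absidia or Mucor strain selected by screening), glucose–peptone medium, air, 28 °C; EtOAc extraction
Reagents that add atoms: dioxygen, O=O
Why: Enzymatic (P450 monooxygenase) C–H hydroxylation, a reaction type known for santonin-type lactones in fungal cultures; oxygen rebound with retention at the exposed equatorial 8α C–H should give the equatorial 8α-alcohol (8S).

Step 2
Reactants: 2 artemisin; 3 tert-butyldimethylsilyl chloride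
Product: 4 8α-(tert-butyldimethylsilyloxy)-α-santonin
Conditions: TBSCl, imidazole, DMF, rt
Reagents that add atoms: tert-butyldimethylsilyl chloride (3), CC(C)(C)[Si](C)(C)Cl
Why: Silyl ether formation at the only hydroxyl; the ether withstands peroxide, hydrazine, aluminium alkoxide, amide base and oxidants used up to step 10.

Step 3
Reactants: 4 8α-(tert-butyldimethylsilyloxy)-α-santonin
Product: 5 1α,2α-epoxy-8α-(tert-butyldimethylsilyloxy)-3-oxoeudesm-4-en-12,6α-olide
Conditions: t-BuOOH, BnNMe3OH (cat.), THF, 0 °C → rt
Reagents that add atoms: tert-butyl hydroperoxide, CC(C)(C)OO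
Why: Weitz–Scheffer nucleophilic epoxidation; the peroxide anion adds to C1, the unsubstituted β-carbon of the cross-conjugated dienone (C5 is fully substituted), from the α face opposite the C10 methyl, as with steroidal 1,4-dien-3-ones. Anhydrous conditions avoid opening of the lactone.

Step 4
Reactants: 5 1α,2α-epoxy-8α-(tert-butyldimethylsilyloxy)-3-oxoeudesm-4-en-12,6α-olide
Product: 7 1α-hydroxy-8α-(tert-butyldimethylsilyloxy)eudesma-2,4-dien-12,6α-olide, via C3 hydrazone 6 (not isolated)
Conditions: N2H4·H2O, AcOH (cat.), MeOH, 0 °C → rt
Reagents that add atoms: hydrazine, NN (nitrogen stays in 6 only and leaves as N2)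
Why: Wharton transposition; hydrazone 6 opens the oxirane to an allylic diazene that loses N2, which places C2=C3 next to C4=C5 and leaves the C1–O bond untouched, so the 1α configuration of the epoxide is kept.

Step 5
Reactants: 7 1α-hydroxy-8α-(tert-butyldimethylsilyloxy)eudesma-2,4-dien-12,6α-olide
Product: 9 2α,3α:4α,5α-diepoxy-1α-hydroxy-8α-(tert-butyldimethylsilyloxy)eudesman-12,6α-olide, via 2α,5α-endoperoxide 8 (not isolated)
Conditions: O2, tetraphenylporphyrin (sensitizer), visible light, CH2Cl2, −30 °C; then Co(TPP) (5 mol %, divalent cobalt), −30 → 0 °C
Reagents that add atoms: dioxygen, O=O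
Why: Singlet-oxygen [4+2] cycloaddition to the homoannular diene from the α face (the C10 methyl shields the β face, as in steroidal 2,4-dienes; the allylic 1α-hydroxyl can assist), then cobalt-porphyrin rearrangement of the bicyclic endoperoxide to the syn bis-epoxide. Both oxiranes inherit the α face, which sets C2, C3, C4 and C5 in one operation.

Step 6
Reactants: 9 2α,3α:4α,5α-diepoxy-1α-hydroxy-8α-(tert-butyldimethylsilyloxy)eudesman-12,6α-olide
Product: 10 2α,3α-epoxy-1α,5α-dihydroxy-8α-(tert-butyldimethylsilyloxy)eudesm-4(15)-en-12,6α-olide
Conditions: Al(OiPr)3, toluene, 110 °C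
Reagents that add atoms: none
Why: Aluminium-alkoxide isomerisation of an epoxide to an allylic alcohol by syn β-elimination; only the C15 hydrogens can reach the oxygen-bound aluminium alkoxide on the α face (H3 and H6 are β, C10 has no hydrogen), so C4–O breaks and the 5α-alkoxide with C4=C15 results. The 2,3-oxirane has no syn β-hydrogen and should stay.

Step 7
Reactants: 10 2α,3α-epoxy-1α,5α-dihydroxy-8α-(tert-butyldimethylsilyloxy)eudesm-4(15)-en-12,6α-olide
Product: 13 2α,3α-epoxy-1α,5α-dihydroxy-8α-(tert-butyldimethylsilyloxy)eudesma-4(15),11(13)-dien-12,6α-olide, via 11β-phenylselenide 11 (not isolated), via selenoxide 12 (not isolated)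
Conditions: LiN(iPr)2 (3.3 equiv), THF, −78 °C; PhSeBr, −78 → −40 °C; then AcOH, 30 % H2O2, 0 °C → rt
Reagents that add atoms: benzeneselenenyl bromide, Br[Se]c1ccccc1 (selenium and phenyl stay in 11 and 12 only); hydrogen peroxide, OO (oxygen stays in 12 only)
Why: Lactone enolate selenenylation and selenoxide syn-elimination; two equivalents of base are taken up by the hydroxyls, and the 1α-alkoxide is cis to the oxirane so no Payne rearrangement is open. In the trans-fused lactone selenium enters trans to H7, so only the methyl hydrogens are syn and the exocyclic C11=C13 bond forms.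

Step 8
Reactants: 13 2α,3α-epoxy-1α,5α-dihydroxy-8α-(tert-butyldimethylsilyloxy)eudesma-4(15),11(13)-dien-12,6α-olide
Product: 14 2α,3α-epoxy-5α-hydroxy-1-oxo-8α-(tert-butyldimethylsilyloxy)eudesma-4(15),11(13)-dien-12,6α-olide
Conditions: Dess–Martin periodinane, CH2Cl2, 0 °C → rt
Reagents that add atoms: none
Why: Dess–Martin oxidation of the only secondary alcohol; the tertiary allylic 5α-hydroxyl is inert, and the neutral medium avoids retro-aldol cleavage of the β-hydroxy ketone.

Step 9
Reactants: 14 2α,3α-epoxy-5α-hydroxy-1-oxo-8α-(tert-butyldimethylsilyloxy)eudesma-4(15),11(13)-dien-12,6α-olide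
Product: 15 2α,3α-epoxy-1β,5α-dihydroxy-8α-(tert-butyldimethylsilyloxy)eudesma-4(15),11(13)-dien-12,6α-olide
Conditions: Me4NBH(OAc)3, MeCN/AcOH, −20 °C
Reagents that add atoms: none
Why: Hydroxyl-directed triacetoxyborohydride reduction (Evans–Saksena type); the axial 5α-hydroxyl binds boron and delivers hydride through a six-membered transition state to the α face of C1, giving the equatorial 1β-alcohol anti to O5. This weak hydride donor does not reduce the α-methylene lactone.

Step 10
Reactants: 15 2α,3α-epoxy-1β,5α-dihydroxy-8α-(tert-butyldimethylsilyloxy)eudesma-4(15),11(13)-dien-12,6α-olide; 16 methanesulfonyl chloride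
Product: 17 2α,3α-epoxy-5α-hydroxy-1β-mesyloxy-8α-(tert-butyldimethylsilyloxy)eudesma-4(15),11(13)-dien-12,6α-olide
Conditions: MsCl, Et3N, CH2Cl2, −20 → 0 °C
Reagents that add atoms: methanesulfonyl chloride (16), CS(=O)(=O)Cl
Why: Sulfonylation through sulfene, which reaches the hindered secondary 1β-hydroxyl and leaves the tertiary 5α-hydroxyl free; triethylamine is too weak a base to start the fragmentation.

Step 11
Reactants: 17 2α,3α-epoxy-5α-hydroxy-1β-mesyloxy-8α-(tert-butyldimethylsilyloxy)eudesma-4(15),11(13)-dien-12,6α-olide
Product: 18 2α,3α-epoxy-5α,8α-dihydroxy-1β-mesyloxyeudesma-4(15),11(13)-dien-12,6α-olide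
Conditions: Bu4NF, AcOH (1:1), THF, 0 °C → rt
Reagents that add atoms: none
Why: Fluoride-mediated desilylation on the rigid decalin; acetic acid buffering keeps O5 and O8 protonated, which suppresses premature fragmentation and lactone migration to O8.

Step 12
Reactants: 18 2α,3α-epoxy-5α,8α-dihydroxy-1β-mesyloxyeudesma-4(15),11(13)-dien-12,6α-olide; 19 methacryloyl chloride
Product: 20 2α,3α-epoxy-5α-hydroxy-1β-mesyloxy-8α-methacryloyloxyeudesma-4(15),11(13)-dien-12,6α-olide
Conditions: methacryloyl chloride, Et3N, DMAP (cat.), CH2Cl2, 0 °C
Reagents that add atoms: methacryloyl chloride (19), C=C(C)C(=O)Cl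
Why: Acylation under nucleophilic catalysis; O8 is the only secondary hydroxyl at this stage and the tertiary O5 does not compete, so the ester that the target needs is placed without any selectivity problem.

Step 13
Reactants: 20 2α,3α-epoxy-5α-hydroxy-1β-mesyloxy-8α-methacryloyloxyeudesma-4(15),11(13)-dien-12,6α-olide
Product: 22 2,3-epoxy-8-methacryloyloxygermacra-1(10)E,4(15),11(13)-trien-5-on-12,6-olide, via potassium C5-alkoxide 21 (not isolated)
Conditions: KN(SiMe3)2 (1.05 equiv), THF, −78 → −20 °C; pH 7 buffer
Reagents that add atoms: potassium bis(trimethylsilyl)amide, C[Si](C)(C)[N-][Si](C)(C)C.[K+] (potassium stays in 21 only)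
Why: Wharton–Grob fragmentation of a cyclic 1,3-diol monosulfonate; the closest known reaction type is the base-induced opening of decalin-1,3-diol monosulfonates to (E)-cyclodec-5-enones. The amide base deprotonates the tertiary 5α-hydroxyl to alkoxide 21, and in one concerted event an oxygen lone pair forms C5=O, the C5–C10 σ bond becomes the C1=C10 π bond and mesylate leaves C1. No ring is closed by bond formation: the ten-membered ring appears because the bond shared by ring A and ring B is cut, so rules for modes of ring closure do not apply and no penalty for medium-ring cyclisation is paid. No stereocentre is created (C1, C5 and C10 become trigonal); the new stereo element is the olefin geometry, fixed as E because C9–C10 and C1–C2 are anti about C1–C10 in the trans-decalin. The selectivity needed is fragmentation over oxetane formation, elimination and attack of base on the three acceptor groups. The pseudo-equatorial 1β-sulfonate is anti-periplanar to C5–C10 (the oxirane and the C4 methylene flatten ring A to a half-chair without changing this), H2 is syn to the leaving group so no anti elimination is open, and a hindered amide base in stoichiometric amount at low temperature leaves the esters alone. The ketone formed is neutral, so the product is not exposed to alkoxide, and the cold quench guards C6 against epimerisation.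

Step 14
Reactants: 22 2,3-epoxy-8-methacryloyloxygermacra-1(10)E,4(15),11(13)-trien-5-on-12,6-olide
Product: 23 (1R,10R)-1,10:2,3-diepoxy-8-methacryloyloxygermacra-4(15),11(13)-dien-5-on-12,6-olide
Conditions: dimethyldioxirane, acetone/CH2Cl2, −20 → 0 °C
Reagents that add atoms: dimethyldioxirane, CC1(C)OO1
Why: Dioxirane epoxidation under neutral conditions; C1=C10 is the only olefin not conjugated to a carbonyl. Attack from the periphery on the conformer inherited from the decalin (C14 methyl on the β face, inner face blocked by C5 across the ring) should give the trans-oxirane with 1R,10R configuration.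

Step 15
Reactants: 23 (1R,10R)-1,10:2,3-diepoxy-8-methacryloyloxygermacra-4(15),11(13)-dien-5-on-12,6-olide
Product: 24 ACon1_002091, (1R,2S,3S,5R,6S,7R,8S,10R)-1,10:2,3-diepoxy-5-hydroxygermacra-4(15),11(13)-dien-12,6-olide 8-methacrylate
Conditions: NaBH4, CeCl3·7H2O, MeOH, −78 °C
Reagents that add atoms: none
Why: Luche reduction; the cerium salt directs hydride to 1,2-addition at the C5 enone, and at −78 °C the α-methylene lactone and the methacrylate should not be reduced. Peripheral hydride delivery to the carbonyl, whose oxygen keeps the α orientation it had in the decalin, should set 5R.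

## Compound list

1 | α-santonin, (11S)-3-oxoeudesma-1,4-dien-12,6α-olide | C[C@H]1[C@@H]2CC[C@]3(C=CC(=O)C(=C3[C@H]2OC1=O)C)C | starting material
2 | artemisin, 8α-hydroxy-α-santonin | C[C@H]1[C@@H]2[C@@H](O)C[C@@]3(C)C=CC(=O)C(C)=C3[C@H]2OC1=O | intermediate
3 | tert-butyldimethylsilyl chloride | CC(C)(C)[Si](C)(C)Cl | starting material
4 | 8α-(tert-butyldimethylsilyloxy)-α-santonin | C[C@H]1[C@@H]2[C@@H](O[Si](C)(C)C(C)(C)C)C[C@@]3(C)C=CC(=O)C(C)=C3[C@H]2OC1=O | intermediate
5 | 1α,2α-epoxy-8α-(tert-butyldimethylsilyloxy)-3-oxoeudesm-4-en-12,6α-olide | C[C@H]1[C@@H]2[C@@H](O[Si](C)(C)C(C)(C)C)C[C@@]3(C)[C@H]4O[C@H]4C(=O)C(C)=C3[C@H]2OC1=O | intermediate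
6 | C3 hydrazone of 5 (NH2 syn to C2) | C[C@H]1[C@@H]2[C@@H](O[Si](C)(C)C(C)(C)C)C[C@@]3(C)[C@H]4O[C@H]4/C(=N\N)C(C)=C3[C@H]2OC1=O | intermediate (not isolated)
7 | 1α-hydroxy-8α-(tert-butyldimethylsilyloxy)eudesma-2,4-dien-12,6α-olide | C[C@H]1[C@@H]2[C@@H](O[Si](C)(C)C(C)(C)C)C[C@@]3(C)[C@@H](O)C=CC(C)=C3[C@H]2OC1=O | intermediate
8 | 2α,5α-epidioxy-1α-hydroxy-8α-(tert-butyldimethylsilyloxy)eudesm-3-en-12,6α-olide | C[C@H]1[C@@H]2[C@@H](O[Si](C)(C)C(C)(C)C)C[C@@]3(C)[C@@H](O)[C@@H]4C=C(C)[C@]3(OO4)[C@H]2OC1=O | intermediate (not isolated)
9 | 2α,3α:4α,5α-diepoxy-1α-hydroxy-8α-(tert-butyldimethylsilyloxy)eudesman-12,6α-olide | C[C@H]1[C@@H]2[C@@H](O[Si](C)(C)C(C)(C)C)C[C@@]3(C)[C@@H](O)[C@H]4O[C@H]4[C@@]5(C)O[C@@]35[C@H]2OC1=O | intermediate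
10 | 2α,3α-epoxy-1α,5α-dihydroxy-8α-(tert-butyldimethylsilyloxy)eudesm-4(15)-en-12,6α-olide | C[C@H]1[C@@H]2[C@@H](O[Si](C)(C)C(C)(C)C)C[C@@]3(C)[C@@H](O)[C@H]4O[C@H]4C(=C)[C@]3(O)[C@H]2OC1=O | intermediate
11 | 11β-phenylseleno derivative of 10 (11α-methyl) | C[C@@]1([Se]c5ccccc5)[C@@H]2[C@@H](O[Si](C)(C)C(C)(C)C)C[C@@]3(C)[C@@H](O)[C@H]4O[C@H]4C(=C)[C@]3(O)[C@H]2OC1=O | intermediate (not isolated)
12 | selenoxide of 11 (both epimers at selenium) | C[C@@]1([Se](=O)c5ccccc5)[C@@H]2[C@@H](O[Si](C)(C)C(C)(C)C)C[C@@]3(C)[C@@H](O)[C@H]4O[C@H]4C(=C)[C@]3(O)[C@H]2OC1=O | intermediate (not isolated)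
13 | 2α,3α-epoxy-1α,5α-dihydroxy-8α-(tert-butyldimethylsilyloxy)eudesma-4(15),11(13)-dien-12,6α-olide | C=C1[C@@H]2[C@@H](O[Si](C)(C)C(C)(C)C)C[C@@]3(C)[C@@H](O)[C@H]4O[C@H]4C(=C)[C@]3(O)[C@H]2OC1=O | intermediate
14 | 2α,3α-epoxy-5α-hydroxy-1-oxo-8α-(tert-butyldimethylsilyloxy)eudesma-4(15),11(13)-dien-12,6α-olide | C=C1[C@@H]2[C@@H](O[Si](C)(C)C(C)(C)C)C[C@@]3(C)C(=O)[C@H]4O[C@H]4C(=C)[C@]3(O)[C@H]2OC1=O | intermediate
15 | 2α,3α-epoxy-1β,5α-dihydroxy-8α-(tert-butyldimethylsilyloxy)eudesma-4(15),11(13)-dien-12,6α-olide | C=C1[C@@H]2[C@@H](O[Si](C)(C)C(C)(C)C)C[C@@]3(C)[C@H](O)[C@H]4O[C@H]4C(=C)[C@]3(O)[C@H]2OC1=O | intermediate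
16 | methanesulfonyl chloride | CS(=O)(=O)Cl | starting material
17 | 2α,3α-epoxy-5α-hydroxy-1β-mesyloxy-8α-(tert-butyldimethylsilyloxy)eudesma-4(15),11(13)-dien-12,6α-olide | C=C1[C@@H]2[C@@H](O[Si](C)(C)C(C)(C)C)C[C@@]3(C)[C@H](OS(C)(=O)=O)[C@H]4O[C@H]4C(=C)[C@]3(O)[C@H]2OC1=O | intermediate
18 | 2α,3α-epoxy-5α,8α-dihydroxy-1β-mesyloxyeudesma-4(15),11(13)-dien-12,6α-olide | C=C1[C@@H]2[C@@H](O)C[C@@]3(C)[C@H](OS(C)(=O)=O)[C@H]4O[C@H]4C(=C)[C@]3(O)[C@H]2OC1=O | intermediate
19 | methacryloyl chloride | C=C(C)C(=O)Cl | starting material
20 | 2α,3α-epoxy-5α-hydroxy-1β-mesyloxy-8α-methacryloyloxyeudesma-4(15),11(13)-dien-12,6α-olide (trans-decalin, mesylate equatorial) | C=C1[C@@H]2[C@@H](OC(=O)C(C)=C)C[C@@]3(C)[C@H](OS(C)(=O)=O)[C@H]4O[C@H]4C(=C)[C@]3(O)[C@H]2OC1=O | intermediate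
21 | potassium 5α-alkoxide of 20 | C=C1[C@@H]2[C@@H](OC(=O)C(C)=C)C[C@@]3(C)[C@H](OS(C)(=O)=O)[C@H]4O[C@H]4C(=C)[C@]3([O-])[C@H]2OC1=O.[K+] | intermediate (not isolated)
22 | 2,3-epoxy-8-methacryloyloxygermacra-1(10)E,4(15),11(13)-trien-5-on-12,6-olide (C2, C3, C6, C7, C8 as in 20) | C=C1[C@@H]2[C@@H](OC(=O)C(C)=C)C/C(C)=C/[C@H]3O[C@H]3C(=C)C(=O)[C@H]2OC1=O | intermediate
23 | (1R,10R)-1,10:2,3-diepoxy-8-methacryloyloxygermacra-4(15),11(13)-dien-5-on-12,6-olide | C=C1[C@@H]2[C@@H](OC(=O)C(C)=C)C[C@@]3(C)O[C@@H]3[C@H]3O[C@H]3C(=C)C(=O)[C@H]2OC1=O | intermediate
24 | ACon1_002091, (1R,2S,3S,5R,6S,7R,8S,10R)-1,10:2,3-diepoxy-5-hydroxygermacra-4(15),11(13)-dien-12,6-olide 8-methacrylate | C=C(C)C(=O)O[C@H]1C[C@@]2(C)O[C@@H]2[C@H]2O[C@H]2C(=C)[C@@H](O)[C@H]2OC(=O)C(=C)[C@@H]21 | target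

## Step count and least certain steps

Total step count: 15. Longest linear sequence: 15 steps, from 1 to 24 (the route is fully linear; 3, 16 and 19 are single-step reagents).

Step 13 (key step). The most likely failure is attack of base or alkoxide on the methacrylate or the α-methylene lactone before the fragmentation occurs. The second is intramolecular displacement of the sulfonate by the alkoxide (oxetane formation) if ring A twists away from the anti-periplanar arrangement. Base-induced epimerisation at C6 of the new α-oxygenated ketone is a third possibility. Fallback: the ring opening is moved one stage earlier and the ester is placed after it. The route is left at 17, whose only ester is the lactone; KOtBu in THF at −20 °C should give the silyl ether 2,3-epoxy-8-(tert-butyldimethylsilyloxy)germacra-1(10)E,4(15),11(13)-trien-5-on-12,6-olide F1. Dimethyldioxirane should convert it into the (1R,10R)-1,10-epoxide F2, buffered Bu4NF/AcOH should free the 8-hydroxy diepoxy ketone F3, and acylation with 19 (Et3N, DMAP) returns to the route at 23.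

Step 1. Hydroxylation at other positions (C11, C9), reduction of the C1=C2 bond by the organism or low conversion would give poor site selectivity and throughput, because the enzyme and not the substrate decides where oxygen goes. Fallback: the enzymatic oxidation is replaced by reagent-controlled aliphatic C–H hydroxylation of 1. This would use a bulky aminopyridine complex of Mn(OTf)2 (divalent manganese) with H2O2 and a carboxylic acid in a fluorinated alcohol, which protects the alcohol product from further oxidation. Santonin has only two methylene groups; C9 is neopentylic, and the equatorial 8α C–H is the most accessible. This sets out from 1 and returns at 2 without a new compound (F0).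

Step 4. Hydrazinolysis of the strained γ-lactone, slow condensation at the hindered conjugated C3 ketone, or acid-induced loss of water from the dienol could erode the transposition. Fallback: the hydrazone pathway is replaced by a radical deoxygenative epoxide opening. From 5, NaBH4/CeCl3·7H2O should give the epoxy alcohol 1α,2α-epoxy-3α-hydroxy-8α-(tert-butyldimethylsilyloxy)eudesm-4-en-12,6α-olide F4 (the C3 configuration is lost later). 1,1'-Thiocarbonyldiimidazole converts it into the O-(imidazol-1-ylthiocarbonyl) derivative F5. Bu3SnH/AIBN in toluene at 80 °C then generates the C3 radical, which opens the adjacent oxirane and gives 7 after hydrogen transfer (Barton–McCombie-type fragmentation), returning to the route at 7.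

Step 6 (with step 5). Lewis-acid-induced opening or rearrangement of the bis-epoxide, or transesterification of the lactone at 110 °C, could erode regiocontrol. Fallback: the bis-epoxide is avoided. From 7, hydroxyl-directed epoxidation with VO(acac)2/t-BuOOH should give the mono-epoxide 2α,3α-epoxy-1α-hydroxy-8α-(tert-butyldimethylsilyloxy)eudesm-4-en-12,6α-olide F6. A Schenck ene reaction of singlet oxygen on the remaining tetrasubstituted olefin can take only the C15 hydrogens on the α face, and should give the 5α-hydroperoxide F7 with C4=C15. Triphenylphosphine reduces F7 to 10, where the route is rejoined.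

Step 15. Hydride delivery to the wrong carbonyl face is possible if the enone unit rotates in the flexible ring, because the facial bias rests on the ring conformation alone. Some 1,4-reduction of the acceptors could also occur. Fallback: substrate control is replaced by reagent control. Corey–Bakshi–Shibata reduction of 23 with catecholborane and the 2-methyl-oxazaborolidine enantiomer that delivers hydride to the required face, at −78 °C in toluene, is 1,2-selective for enones and uses no nucleophilic hydride. It leads from 23 to 24 without a new compound (F0).

## Further compounds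

F1 | step 13 | 2,3-epoxy-8-(tert-butyldimethylsilyloxy)germacra-1(10)E,4(15),11(13)-trien-5-on-12,6-olide | C=C1[C@@H]2[C@@H](O[Si](C)(C)C(C)(C)C)C/C(C)=C/[C@H]3O[C@H]3C(=C)C(=O)[C@H]2OC1=O
F2 | step 13 | (1R,10R)-1,10:2,3-diepoxy-8-(tert-butyldimethylsilyloxy)germacra-4(15),11(13)-dien-5-on-12,6-olide | C=C1[C@@H]2[C@@H](O[Si](C)(C)C(C)(C)C)C[C@@]3(C)O[C@@H]3[C@H]3O[C@H]3C(=C)C(=O)[C@H]2OC1=O
F3 | step 13 | (1R,10R)-1,10:2,3-diepoxy-8-hydroxygermacra-4(15),11(13)-dien-5-on-12,6-olide | C=C1[C@@H]2[C@@H](O)C[C@@]3(C)O[C@@H]3[C@H]3O[C@H]3C(=C)C(=O)[C@H]2OC1=O
F0 | step 1 | none | none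
F4 | step 4 | 1α,2α-epoxy-3α-hydroxy-8α-(tert-butyldimethylsilyloxy)eudesm-4-en-12,6α-olide | C[C@H]1[C@@H]2[C@@H](O[Si](C)(C)C(C)(C)C)C[C@@]3(C)[C@H]4O[C@H]4[C@@H](O)C(C)=C3[C@H]2OC1=O
F5 | step 4 | O-(imidazol-1-ylthiocarbonyl) derivative of F4 | C[C@H]1[C@@H]2[C@@H](O[Si](C)(C)C(C)(C)C)C[C@@]3(C)[C@H]4O[C@H]4[C@@H](OC(=S)n5ccnc5)C(C)=C3[C@H]2OC1=O
F6 | step 6 | 2α,3α-epoxy-1α-hydroxy-8α-(tert-butyldimethylsilyloxy)eudesm-4-en-12,6α-olide | C[C@H]1[C@@H]2[C@@H](O[Si](C)(C)C(C)(C)C)C[C@@]3(C)[C@@H](O)[C@H]4O[C@H]4C(C)=C3[C@H]2OC1=O
F7 | step 6 | 2α,3α-epoxy-5α-hydroperoxy-1α-hydroxy-8α-(tert-butyldimethylsilyloxy)eudesm-4(15)-en-12,6α-olide | C[C@H]1[C@@H]2[C@@H](O[Si](C)(C)C(C)(C)C)C[C@@]3(C)[C@@H](O)[C@H]4O[C@H]4C(=C)[C@]3(OO)[C@H]2OC1=O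
F0 | step 15 | none | none
A1 | alternative 1 | 1,10:2,3-diepoxygermacra-4E,11(13)-dien-12,6-olide 8-methacrylate | C=C(C)C(=O)O[C@H]1C[C@@]2(C)O[C@@H]2[C@H]2O[C@H]2/C(C)=C/[C@H]2OC(=O)C(=C)[C@@H]21
A2 | alternative 2 | 8-(dimethylphenylsilyl)-5-(4-methoxybenzyloxy)cyclodeca-1(10)E,2Z,4(15)-trien-6-one (germacrane numbering) | C[Si](C)(c1ccccc1)[C@H]1C/C(C)=C/C=C\C(=C)[C@@H](OCc2ccc(OC)cc2)C(=O)C1
A3 | alternative 3 | 1,10-epoxygermacra-2Z,4(15),11(13)-trien-5-ol-12,6-olide 8-methacrylate | C=C(C)C(=O)O[C@H]1C[C@@]2(C)O[C@@H]2/C=C\C(=C)[C@@H](O)[C@H]2OC(=O)C(=C)[C@@H]21
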